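**Strategy.** The target is cut at the CH2–CH bond between the two cyclopentanone rings into two molecules of the α-methylene ketone suberosenone (Michael dimerisation). In each half the gem-dimethylcyclopentane ring (quaternary bridgehead, CH2, CMe2, bridgehead CH, bridge CH) is the five-membered ring of a bicyclo[3.2.1]octane, and its CMe2–CH bond is made by ring expansion of a cyclobutane. A [4.3.2]propellane carbinol, from head-to-tail [2+2] photocycloaddition of isobutylene to a citronellal-derived hydrindenone, ionises in acid; the CMe2 carbon shifts from the central carbon to the carbinol carbon, which creates the bridged tricycle in one operation, and both carbinol epimers converge on one enone.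

Key step: step 7

Remark on the chemistry: the carbinol centres made in steps 5 and 10 are destroyed in steps 7 and 11, so those compounds are carried as epimer mixtures and drawn without a descriptor at that carbon. Locants of the tricyclic compounds follow tricyclo[4.3.2.0^{1,5}]undecane: C1 quaternary bridgehead, C2–C4 the other carbons of the five-membered ketone ring, C5 bridge CH, C6 bridgehead CH, C9 CHMe, C10 CH2, C11 CMe2. Primed locants denote the half of the dimer that carries the saturated CH2 link.

Step 1
Reactants: 1 (S)-citronellal; 2 ethyl acrylate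
Product: 3 ethyl (6S)-6,10-dimethyl-4-oxoundec-9-enoate
Conditions: 3-benzyl-5-(2-hydroxyethyl)-4-methylthiazolium chloride (cat.), Et3N (cat.), EtOH, 80 °C
Reagents that add atoms: none
Why: Stetter reaction, in which the thiazolium carbene turns the aldehyde carbon into an acyl anion equivalent that adds 1,4 to the acrylate, should give the 1,4-keto ester without touching the remote stereocentre or the trisubstituted alkene.

Step 2
Reactants: 3 ethyl (6S)-6,10-dimethyl-4-oxoundec-9-enoate
Product: 4 2-[(2S)-6-methylhept-5-en-2-yl]cyclopentane-1,3-dione
Conditions: KOtBu, tBuOH–THF, reflux; aq HCl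
Reagents that add atoms: none
Why: Intramolecular Claisen (Dieckmann-type) acylation of the ketone enolate at the CH2 that carries the branched chain closes the five-membered ring and is driven by formation of the stabilised 1,3-dione enolate, as in the classical preparation of 2-alkylcyclopentane-1,3-diones from 4-oxoalkanoates.

Step 3
Reactants: 4 2-[(2S)-6-methylhept-5-en-2-yl]cyclopentane-1,3-dione
Product: 5 3-iodo-2-[(2S)-6-methylhept-5-en-2-yl]cyclopent-2-en-1-one
Conditions: PPh3, I2, Et3N, MeCN, rt then reflux
Reagents that add atoms: iodine, II
Why: The enol oxygen is activated as an oxyphosphonium salt and replaced by iodide through addition–elimination (β-iodo enone formation from a 1,3-dione), and the two carbonyls of the dione are equivalent so only one product can form.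

Step 4
Reactants: 5 3-iodo-2-[(2S)-6-methylhept-5-en-2-yl]cyclopent-2-en-1-one
Product: 7 (4S)-4-(2-iodo-5-oxocyclopent-1-en-1-yl)pentanal, via secondary ozonide 6 (not isolated)
Conditions: O3, CH2Cl2, −78 °C (Sudan Red 7B end point); then Me2S, −78 °C to rt
Reagents that add atoms: ozone, [O-][O+]=O
Why: Ozonolysis should cleave the electron-rich trisubstituted alkene far faster than the electron-poor tetrasubstituted iodo-enone, and reduction of the ozonide unmasks the aldehyde.

Step 5
Reactants: 7 (4S)-4-(2-iodo-5-oxocyclopent-1-en-1-yl)pentanal
Product: 8 (7S)-4-hydroxy-7-methyl-2,3,4,5,6,7-hexahydro-1H-inden-1-one (both C4 epimers)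
Conditions: CrCl2 (excess), NiCl2 (cat.), DMF, rt, high dilution; aq work-up
Reagents that add atoms: none
Why: Nozaki–Hiyama–Kishi cyclisation, in which the vinylchromium species formed from the activated β-iodo enone adds chemoselectively to the aldehyde, should close the six-membered ring without touching the ketone, and the new carbinol centre is not controlled and need not be.

Step 6
Reactants: 8 (7S)-4-hydroxy-7-methyl-2,3,4,5,6,7-hexahydro-1H-inden-1-one; 9 isobutylene
Product: 10 (1R,5S,6S)-2-hydroxy-5,10,10-trimethyltricyclo[4.3.2.0^{1,6}]undecan-7-one (both C2 epimers)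
Conditions: isobutylene (excess), hν (medium-pressure Hg lamp, uranium-glass filter), CH2Cl2, −78 °C
Reagents that add atoms: none
Why: Enone–alkene [2+2] photocycloaddition through the enone triplet should give the head-to-tail adduct usual for isobutylene (CMe2 on the β-carbon), with the alkene approaching anti to the pseudoaxial C7 methyl, which fixes both central quaternary carbons relative to the methyl centre.

Step 7
Reactants: 10 (1R,5S,6S)-2-hydroxy-5,10,10-trimethyltricyclo[4.3.2.0^{1,6}]undecan-7-one
Product: 12 (1S,5S,6S,9S)-9,11,11-trimethyltricyclo[4.3.2.0^{1,5}]undec-3-en-2-one, via non-conjugated enone 11 (not isolated)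
Conditions: TsOH·H2O (cat.), toluene, 100 °C
Reagents that add atoms: none
Why: Protonation of the carbinol and loss of water, assisted by the antiperiplanar cyclobutane bond in one epimer and passing through the free secondary cation (or the alkene formed from it) in the other, triggers a Wagner–Meerwein 1,2-shift of the CMe2 carbon from the adjacent central carbon to the carbinol carbon, which is the cyclobutylcarbinyl-to-cyclopentyl ring expansion well known for cyclobutyl carbinols and propellane carbinols in acid. This suprafacial 1,2-alkyl shift is the ring-forming event for the gem-dimethylcyclopentane (the four-membered ring grows by one atom; no end-to-end cyclisation is involved) and turns the cyclohexane of the propellane into the six-membered ring of a bicyclo[3.2.1]octane. The resulting tertiary cation at the one-carbon bridge loses a proton from the neighbouring ring CH2 to give 11, which the acid conjugates through its dienol to 12. The bridgehead CH (C6) is fixed by migration on the cyclobutane face, and the bridge CH (C5) is set by reversible γ-protonation that should favour the isomer with the five-membered ketone ring syn to the C10–C11 bridge, because the other isomer puts C4 in a 1,3-diaxial relation to the C9 methyl. The step needs migration of the CMe2 carbon in preference to the central C–C bond or the cyclopentanone CH2, and this is secured by the electron-rich tertiary migrating carbon, by the ketone on the other central carbon, which makes that carbon a poor migrating group and blocks any further shift toward an α-keto cation, and by the absence of strain release for the CH2 shift.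

Step 8
Reactants: 12 (1S,5S,6S,9S)-9,11,11-trimethyltricyclo[4.3.2.0^{1,5}]undec-3-en-2-one
Product: 13 (1S,5S,6S,9S)-9,11,11-trimethyltricyclo[4.3.2.0^{1,5}]undecan-2-one
Conditions: H2 (1 atm), 10% Pd/C, EtOAc, rt
Reagents that add atoms: none
Why: Heterogeneous hydrogenation should saturate the unhindered disubstituted enone double bond, creating no stereocentre and leaving the hindered ketone untouched.

Step 9
Reactants: 13 (1S,5S,6S,9S)-9,11,11-trimethyltricyclo[4.3.2.0^{1,5}]undecan-2-one
Product: 14 (1S,5S,6S,9S)-9,11,11-trimethyl-2-methylidenetricyclo[4.3.2.0^{1,5}]undecane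
Conditions: Ph3PCH3Br, KOtBu, toluene, 90 °C
Reagents that add atoms: methyltriphenylphosphonium bromide, C[P+](c1ccccc1)(c1ccccc1)c1ccccc1.[Br-]
Why: Wittig methylenation in hot toluene should overcome the hindrance of the ketone next to the quaternary carbon, and only a non-stereogenic CH2 is enolisable so nothing can epimerise.

Step 10
Reactants: 14 (1S,5S,6S,9S)-9,11,11-trimethyl-2-methylidenetricyclo[4.3.2.0^{1,5}]undecane
Product: 15 (1S,5S,6S,9S)-9,11,11-trimethyl-2-methylidenetricyclo[4.3.2.0^{1,5}]undecan-3-ol (both C3 epimers)
Conditions: SeO2 (cat.), tBuOOH, CH2Cl2, rt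
Reagents that add atoms: selenium dioxide, O=[Se]=O; tert-butyl hydroperoxide, CC(C)(C)OO
Why: Selenium dioxide allylic oxidation (ene reaction then [2,3]-sigmatropic shift) should hydroxylate the ring CH2, the only allylic C–H position because the other allylic carbon is quaternary, and return the double bond to the exocyclic position.

Step 11
Reactants: 15 (1S,5S,6S,9S)-9,11,11-trimethyl-2-methylidenetricyclo[4.3.2.0^{1,5}]undecan-3-ol
Product: 16 suberosenone, (1S,5S,6S,9S)-9,11,11-trimethyl-2-methylidenetricyclo[4.3.2.0^{1,5}]undecan-3-one
Conditions: Dess–Martin periodinane, CH2Cl2, 0 °C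
Reagents that add atoms: none
Why: Dess–Martin oxidation of the allylic alcohol under neutral, non-nucleophilic conditions should give the sensitive α-methylene ketone without conjugate addition or double-bond migration.

Step 12
Reactants: 16 suberosenone (two molecules)
Product: 19 target, via suberosenone lithium dienolate 17 (not isolated), via Michael adduct lithium enolate 18 (not isolated)
Conditions: LiN(SiMe3)2 (0.5 equiv per 16), THF, −78 to −40 °C; AcOH, −78 °C
Reagents that add atoms: none
Why: Kinetic deprotonation of half of 16 at C4, its only enolisable position, gives a cross-conjugated dienolate that adds through C4 to the exocyclic methylene of the second molecule (Michael addition) on the convex face of the five-membered ring, anti to the exo methyl on C11, and protonation of the adduct enolate at C2′ from the face opposite the C9′ methyl should complete the stereochemistry.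

**Compound list**

1 | (S)-citronellal, (3S)-3,7-dimethyloct-6-enal | CC(C)=CCC[C@H](C)CC=O | starting material
2 | ethyl acrylate | C=CC(=O)OCC | starting material
3 | ethyl (6S)-6,10-dimethyl-4-oxoundec-9-enoate | CC(C)=CCC[C@H](C)CC(=O)CCC(=O)OCC | intermediate
4 | 2-[(2S)-6-methylhept-5-en-2-yl]cyclopentane-1,3-dione (drawn as the diketone, largely enolised) | CC(C)=CCC[C@H](C)C1C(=O)CCC1=O | intermediate
5 | 3-iodo-2-[(2S)-6-methylhept-5-en-2-yl]cyclopent-2-en-1-one | CC(C)=CCC[C@H](C)C1=C(I)CCC1=O | intermediate
6 | secondary ozonide of 5, 3-[(3S)-3-(2-iodo-5-oxocyclopent-1-en-1-yl)butyl]-5,5-dimethyl-1,2,4-trioxolane | CC1(C)OOC(CC[C@H](C)C2=C(I)CCC2=O)O1 | intermediate (not isolated)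
7 | (4S)-4-(2-iodo-5-oxocyclopent-1-en-1-yl)pentanal | O=CCC[C@H](C)C1=C(I)CCC1=O | intermediate
8 | (7S)-4-hydroxy-7-methyl-2,3,4,5,6,7-hexahydro-1H-inden-1-one, both C4 epimers | OC1CC[C@H](C)C2=C1CCC2=O | intermediate
9 | isobutylene (2-methylpropene) | CC(C)=C | starting material
10 | (1R,5S,6S)-2-hydroxy-5,10,10-trimethyltricyclo[4.3.2.0^{1,6}]undecan-7-one, both C2 epimers; [4.3.2]propellane with the CMe2 on the cyclobutane carbon bonded to the carbinol-side central carbon and the methyl anti to the cyclobutane | OC1CC[C@H](C)[C@@]2(C(=O)CC3)CC(C)(C)[C@@]123 | intermediate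
11 | (1S,6R,9S)-9,11,11-trimethyltricyclo[4.3.2.0^{1,5}]undec-4-en-2-one | O=C1CC=C2[C@@H]3CC[C@H](C)[C@]12CC3(C)C | intermediate (not isolated)
12 | (1S,5S,6S,9S)-9,11,11-trimethyltricyclo[4.3.2.0^{1,5}]undec-3-en-2-one; H-5 on the face of the five-membered ring syn to C9 | O=C1C=C[C@H]2[C@@H]3CC[C@H](C)[C@]12CC3(C)C | intermediate
13 | (1S,5S,6S,9S)-9,11,11-trimethyltricyclo[4.3.2.0^{1,5}]undecan-2-one | O=C1CC[C@H]2[C@@H]3CC[C@H](C)[C@]12CC3(C)C | intermediate
14 | (1S,5S,6S,9S)-9,11,11-trimethyl-2-methylidenetricyclo[4.3.2.0^{1,5}]undecane | C=C1CC[C@H]2[C@@H]3CC[C@H](C)[C@]12CC3(C)C | intermediate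
15 | (1S,5S,6S,9S)-9,11,11-trimethyl-2-methylidenetricyclo[4.3.2.0^{1,5}]undecan-3-ol, both C3 epimers | C=C1C(O)C[C@H]2[C@@H]3CC[C@H](C)[C@]12CC3(C)C | intermediate
16 | suberosenone, (1S,5S,6S,9S)-9,11,11-trimethyl-2-methylidenetricyclo[4.3.2.0^{1,5}]undecan-3-one | C=C1C(=O)C[C@H]2[C@@H]3CC[C@H](C)[C@]12CC3(C)C | intermediate
17 | lithium dienolate of suberosenone (C3–O–Li, C3=C4) | C=C1C(O[Li])=C[C@H]2[C@@H]3CC[C@H](C)[C@]12CC3(C)C | intermediate (not isolated)
18 | lithium enolate of the Michael adduct (C2′=C3′–O–Li) | C=C1C(=O)[C@H](CC2=C(O[Li])C[C@H]3[C@@H]4CC[C@H](C)[C@]23CC4(C)C)[C@H]2[C@@H]3CC[C@H](C)[C@]12CC3(C)C | intermediate (not isolated)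
19 | target; the (1S,4R,5R,6S,9S) half carries the CH2 link at C4 on the ring face of H-5, and the (1′S,2′S,5′S,6′S,9′S) half carries it at C2′ on the face syn to C9′ | C=C1C(=O)[C@H](C[C@@H]2C(=O)C[C@H]3[C@@H]4CC[C@H](C)[C@]23CC4(C)C)[C@H]2[C@@H]3CC[C@H](C)[C@]12CC3(C)C | target

**Step count.** Total: 12 steps. Longest linear sequence: 12 steps from (S)-citronellal.

**Steps most likely to fail**

Step 7. After the 1,2-shift, re-protonation at the bridge carbon C5 may not discriminate the two ring-fusion configurations well enough, or conjugation may stall. The fallback sets out from 11, which is isolated when the acid treatment is stopped after the shift (shorter time, NaHCO3 quench). NaBH4 in MeOH should reduce the ketone from the face opposite the C9 methyl to give the homoallylic alcohol F1, with the hydroxyl on the ring face syn to C9. Hydroxyl-directed hydrogenation with [Ir(cod)(PCy3)(py)]PF6 and H2 in CH2Cl2 then delivers hydrogen to C5 from the hydroxyl-bearing face and gives the saturated alcohol F2. Dess–Martin oxidation of F2 comes back to the route at 13.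

Step 6. For the carbinol epimer of 8 in which hydroxyl and methyl lie on opposite faces, isobutylene may add to the methyl-bearing face (poor facial selectivity), and that epimer also lacks the antiperiplanar alignment used in step 7. The fallback sets out from 8. The epimers are separated and the (4S,7S) epimer is inverted by Mitsunobu reaction (4-nitrobenzoic acid, PPh3, DIAD, THF) to the ester F3. Methanolysis (K2CO3, MeOH) gives the (4R,7S) alcohol F4, identical with the directly obtained cis epimer, in which hydroxyl and methyl shield the same face. Photocycloaddition of F4 with isobutylene under the conditions of step 6 then gives the single propellane carbinol F5, whose hydroxyl is antiperiplanar to the migrating bond. Treatment of F5 as in step 7 comes back to the route at 12.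

Step 12. The adduct enolate or a second dienolate may add to further suberosenone (oligomerisation), and protonation of the adduct enolate at C2′ may be unselective. The fallback sets out from 16. One portion is converted with LiN(iPr)2 and Me3SiCl (THF, −78 °C) into the silyl dienol ether F6. Mukaiyama–Michael addition of F6 to a second portion of 16 (Me3SiOTf cat., CH2Cl2, −78 °C) with silyl transfer gives the isolable silyl enol ether F7 in a fixed 1:1 stoichiometry. Separate kinetic protodesilylation of F7 (Bu4NF, AcOH, THF, −78 °C) comes back to the route at 19.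

**Further compounds**

F1 | step 7 | 9,11,11-trimethyltricyclo[4.3.2.0^{1,5}]undec-4-en-2-ol, hydroxyl on the ring face syn to C9 | O[C@@H]1CC=C2[C@@H]3CC[C@H](C)[C@]12CC3(C)C
F2 | step 7 | 9,11,11-trimethyltricyclo[4.3.2.0^{1,5}]undecan-2-ol, hydroxyl and H-5 on the ring face syn to C9 | O[C@@H]1CC[C@H]2[C@@H]3CC[C@H](C)[C@]12CC3(C)C
F3 | step 6 | (4R,7S)-7-methyl-1-oxo-2,3,4,5,6,7-hexahydro-1H-inden-4-yl 4-nitrobenzoate | O=C(O[C@@H]1CC[C@H](C)C2=C1CCC2=O)c1ccc(cc1)[N+](=O)[O-]
F4 | step 6 | (4R,7S)-4-hydroxy-7-methyl-2,3,4,5,6,7-hexahydro-1H-inden-1-one | O[C@@H]1CC[C@H](C)C2=C1CCC2=O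
F5 | step 6 | (1R,2R,5S,6S)-2-hydroxy-5,10,10-trimethyltricyclo[4.3.2.0^{1,6}]undecan-7-one | O[C@@H]1CC[C@H](C)[C@@]2(C(=O)CC3)CC(C)(C)[C@@]123
F6 | step 12 | trimethylsilyl dienol ether of suberosenone (C3–OSiMe3, C3=C4) | C=C1C(O[Si](C)(C)C)=C[C@H]2[C@@H]3CC[C@H](C)[C@]12CC3(C)C
F7 | step 12 | trimethylsilyl enol ether of the target (C2′=C3′–OSiMe3) | C=C1C(=O)[C@H](CC2=C(O[Si](C)(C)C)C[C@H]3[C@@H]4CC[C@H](C)[C@]23CC4(C)C)[C@H]2[C@@H]3CC[C@H](C)[C@]12CC3(C)C
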